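**Strategy.** The target is the 2,3-dihydro form of a C2-symmetric 3,3''-biflavone. In each ring C, C3 is α to the C2 carbon that carries O1 and the aryl group, C4 is an aroyl carbon, and C8a lies ortho to it on ring A. The key step uses this: the dienolate of a 1,4-diaryl-1,4-diketone (C2–C3–C3''–C2'', both O1 atoms in place) is C-acylated twice by 2,4,6-trifluorobenzoyl chloride (C3–C4), and each enolate oxygen then displaces an ortho-fluorine (O1–C8a). Both pyranone rings close at the flavone oxidation level. The spare fluorines become the 5,7-oxygens; conjugate monoreduction, kinetic resolution and hydrogenolysis then give the single enantiomer.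

Key step: step 2

Remark: the 2,3-trans (2S,3R) arrangement of the target is the diequatorial, thermodynamically preferred one, so C3 is left to equilibrate in step 4. Atom labels follow flavonoid numbering (doubly primed for the flavone unit). The SMILES of racemate 8 shows both enantiomers joined by a dot.

**Step 1**
Reactants: 1 1-[4-(benzyloxy)phenyl]ethan-1-one; 2 2-bromo-1-[4-(benzyloxy)phenyl]ethan-1-one
Product: 3 1,4-bis[4-(benzyloxy)phenyl]butane-1,4-dione
Conditions: ZnCl2, Et2NH, t-BuOH, toluene, rt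
Reagents that add atoms: none
Why: In this zinc-mediated coupling of a methyl ketone with an α-bromo ketone, the zinc enolate of 1 should add to the carbonyl of 2, the bromo aldolate should close to a zinc cyclopropanolate by 1,3-elimination of bromide, and ring opening of that cyclopropanolate should give the symmetric 1,4-diketone.

**Step 2**
Reactants: 3 1,4-bis[4-(benzyloxy)phenyl]butane-1,4-dione; 4 2,4,6-trifluorobenzoyl chloride
Product: 6 2,2'-bis[4-(benzyloxy)phenyl]-5,5',7,7'-tetrafluoro-4H,4'H-[3,3'-bichromene]-4,4'-dione, via tetraketone 5 (not isolated)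
Conditions: LiN(SiMe3)2 (4.2 equiv), THF, −78 °C; 4 (2.1 equiv), −78 to 0 °C; then DMF, 70 °C
Reagents that add atoms: none
Why: LiN(SiMe3)2 turns 3 into its buta-1,3-diene-1,4-diolate and each of the two central carbons (the future C3 and C3'') attacks the acyl chloride carbon of one molecule of 4 (C3–C4 bond, Claisen-type C-acylation), the acidic 1,3-diketone units of 5 being kept as lithium diketonates by the extra base. On warming in DMF the enolate oxygen on each C2 adds to the ortho C–F carbon of the neighbouring trifluorobenzoyl ring and fluoride leaves (O1–C8a bond, SNAr by addition–elimination), so that the closest known reaction is the one-pot flavone synthesis from a ketone enolate and a 2-fluorobenzoyl chloride, run here in two directions. Each pyranone ring (O1, C2, C3, C4, C4a, C8a) closes in a six-membered addition–elimination at an arene carbon, exo with respect to the C–F bond that breaks, while closure onto the other trifluorophenyl ring would need a seven-membered ring. No stereocenter is formed, because C2 and C3 are sp2 at this oxidation level; they are set in steps 4 and 5. The step needs C- over O-acylation at a crowded enolate carbon and ortho over para displacement of fluoride. The lithium enolate in THF at low temperature favours the carbon, the three fluorines plus the ketone activate the ring, and only an ortho fluorine is within reach of the tethered oxygen.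

**Step 3**
Reactants: 6 2,2'-bis[4-(benzyloxy)phenyl]-5,5',7,7'-tetrafluoro-4H,4'H-[3,3'-bichromene]-4,4'-dione
Product: 7 5,5',7,7'-tetrakis(benzyloxy)-2,2'-bis[4-(benzyloxy)phenyl]-4H,4'H-[3,3'-bichromene]-4,4'-dione
Conditions: BnOH, NaH, DMF, 0 to 50 °C
Reagents that add atoms: benzyl alcohol, OCc1ccccc1
Why: Nucleophilic aromatic substitution should replace the 5- and 7-fluorines, which are ortho and para to the C4 carbonyl of each chromone, by benzyloxide and so put in the protected 5,7-oxygens.

**Step 4**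
Reactants: 7 5,5',7,7'-tetrakis(benzyloxy)-2,2'-bis[4-(benzyloxy)phenyl]-4H,4'H-[3,3'-bichromene]-4,4'-dione
Product: 8 racemic (2RS,3SR)-5,7-bis(benzyloxy)-2-[4-(benzyloxy)phenyl]-3-{5,7-bis(benzyloxy)-2-[4-(benzyloxy)phenyl]-4-oxo-4H-chromen-3-yl}chroman-4-one
Conditions: LiBH(s-Bu)3 (1.05 equiv), THF, −78 °C; aq. NH4Cl; then DBU (cat.), CH2Cl2, rt
Reagents that add atoms: none
Why: Conjugate (1,4) hydride reduction of one chromone at C2 should give a lithium enolate whose electron-rich, bulky C3 deactivates the second, symmetry-equivalent ring, and protonation with base equilibration at C3 should give the diequatorial 2,3-trans racemate.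

**Step 5**
Reactants: 8 racemic (2RS,3SR)-5,7-bis(benzyloxy)-2-[4-(benzyloxy)phenyl]-3-{5,7-bis(benzyloxy)-2-[4-(benzyloxy)phenyl]-4-oxo-4H-chromen-3-yl}chroman-4-one
Product: 9 (2S,3R)-5,7-bis(benzyloxy)-2-[4-(benzyloxy)phenyl]-3-{5,7-bis(benzyloxy)-2-[4-(benzyloxy)phenyl]-4-oxo-4H-chromen-3-yl}chroman-4-one
Conditions: RuCl(p-cymene)(TsDPEN) (cat.) of the handedness that leaves 9 unreduced, HCO2H, Et3N, CH2Cl2, rt, stopped near half conversion
Reagents that add atoms: none
Why: Noyori–Ikariya asymmetric transfer hydrogenation used as a kinetic resolution should reduce the C4 ketone of the (2R,3S) enantiomer much faster and leave the (2S,3R) ketone, the ligand enantiomer being chosen by analogy with 2-arylchroman-4-ones and the sense to be confirmed.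

**Step 6**
Reactants: 9 (2S,3R)-5,7-bis(benzyloxy)-2-[4-(benzyloxy)phenyl]-3-{5,7-bis(benzyloxy)-2-[4-(benzyloxy)phenyl]-4-oxo-4H-chromen-3-yl}chroman-4-one
Product: 10 (2S,3R)-5,7-dihydroxy-2-(4-hydroxyphenyl)-3-[5,7-dihydroxy-2-(4-hydroxyphenyl)-4-oxo-4H-chromen-3-yl]chroman-4-one
Conditions: H2 (1 atm), Pd/C, EtOAc/MeOH, rt
Reagents that add atoms: none
Why: Hydrogenolysis of the six aryl benzyl ethers runs under neutral conditions that cannot open the flavanone ring by retro-oxa-Michael reaction, so C2 and C3 should stay as set.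

**Compound list**
1 | 1-[4-(benzyloxy)phenyl]ethan-1-one | CC(=O)c1ccc(OCc2ccccc2)cc1 | starting material
2 | 2-bromo-1-[4-(benzyloxy)phenyl]ethan-1-one | O=C(CBr)c1ccc(OCc2ccccc2)cc1 | starting material
3 | 1,4-bis[4-(benzyloxy)phenyl]butane-1,4-dione | O=C(CCC(=O)c1ccc(OCc2ccccc2)cc1)c1ccc(OCc2ccccc2)cc1 | intermediate
4 | 2,4,6-trifluorobenzoyl chloride | O=C(Cl)c1c(F)cc(F)cc1F | starting material
5 | 2,3-bis[4-(benzyloxy)benzoyl]-1,4-bis(2,4,6-trifluorophenyl)butane-1,4-dione (tetraketone, formed as its dilithium salt) | O=C(c1c(F)cc(F)cc1F)C(C(=O)c1ccc(OCc2ccccc2)cc1)C(C(=O)c1ccc(OCc2ccccc2)cc1)C(=O)c1c(F)cc(F)cc1F | intermediate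
6 | 2,2'-bis[4-(benzyloxy)phenyl]-5,5',7,7'-tetrafluoro-4H,4'H-[3,3'-bichromene]-4,4'-dione | O=c1c(-c2c(-c3ccc(OCc4ccccc4)cc3)oc3cc(F)cc(F)c3c2=O)c(-c2ccc(OCc3ccccc3)cc2)oc2cc(F)cc(F)c12 | intermediate
7 | 5,5',7,7'-tetrakis(benzyloxy)-2,2'-bis[4-(benzyloxy)phenyl]-4H,4'H-[3,3'-bichromene]-4,4'-dione | O=c1c(-c2c(-c3ccc(OCc4ccccc4)cc3)oc3cc(OCc4ccccc4)cc(OCc4ccccc4)c3c2=O)c(-c2ccc(OCc3ccccc3)cc2)oc2cc(OCc3ccccc3)cc(OCc3ccccc3)c12 | intermediate
8 | racemic (2RS,3SR)-5,7-bis(benzyloxy)-2-[4-(benzyloxy)phenyl]-3-{5,7-bis(benzyloxy)-2-[4-(benzyloxy)phenyl]-4-oxo-4H-chromen-3-yl}chroman-4-one | O=C1c2c(OCc3ccccc3)cc(OCc3ccccc3)cc2O[C@H](c2ccc(OCc3ccccc3)cc2)[C@H]1c1c(-c2ccc(OCc3ccccc3)cc2)oc2cc(OCc3ccccc3)cc(OCc3ccccc3)c2c1=O.O=C1c2c(OCc3ccccc3)cc(OCc3ccccc3)cc2O[C@@H](c2ccc(OCc3ccccc3)cc2)[C@@H]1c1c(-c2ccc(OCc3ccccc3)cc2)oc2cc(OCc3ccccc3)cc(OCc3ccccc3)c2c1=O | intermediate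
9 | (2S,3R)-5,7-bis(benzyloxy)-2-[4-(benzyloxy)phenyl]-3-{5,7-bis(benzyloxy)-2-[4-(benzyloxy)phenyl]-4-oxo-4H-chromen-3-yl}chroman-4-one | O=C1c2c(OCc3ccccc3)cc(OCc3ccccc3)cc2O[C@H](c2ccc(OCc3ccccc3)cc2)[C@H]1c1c(-c2ccc(OCc3ccccc3)cc2)oc2cc(OCc3ccccc3)cc(OCc3ccccc3)c2c1=O | intermediate
10 | (2S,3R)-5,7-dihydroxy-2-(4-hydroxyphenyl)-3-[5,7-dihydroxy-2-(4-hydroxyphenyl)-4-oxo-4H-chromen-3-yl]chroman-4-one | O=C1c2c(O)cc(O)cc2O[C@H](c2ccc(O)cc2)[C@H]1c1c(-c2ccc(O)cc2)oc2cc(O)cc(O)c2c1=O | target

**Step count and risks**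
Total steps: 6. Longest linear sequence: 6 steps (from 1; compounds 2 and 4 are bought).

Steps most likely to fail:

Step 2. The second C-acylation takes place at a carbon next to a fully substituted diketonate, so O-acylation of the enolate or a stop after one acylation may take over. The fallback sets out from 3 and runs the two annulations one after the other. With one equivalent of 4 and LiN(SiMe3)2 in THF, then DMF at 60 °C, 3 should give 2-[4-(benzyloxy)phenyl]-3-{2-[4-(benzyloxy)phenyl]-2-oxoethyl}-5,7-difluoro-4H-chromen-4-one F1, which is isolated. Its remaining ketone would then be C-acylated by 4 under magnesium-mediated soft enolization (MgBr2·OEt2, i-Pr2NEt, CH2Cl2) to give 2-[4-(benzyloxy)phenyl]-3-{1-[4-(benzyloxy)phenyl]-1,3-dioxo-3-(2,4,6-trifluorophenyl)propan-2-yl}-5,7-difluoro-4H-chromen-4-one F2. Ring closure of this compound with K2CO3 in DMF comes back to the route at 6.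

Step 4. Hydride delivery to the tetrasubstituted, aryl-bearing C2 may be slow, so attack at the C4 carbonyl or a second conjugate reduction may compete. The fallback sets out from 7 and activates one chromone carbonyl as an electrophile instead. One equivalent of t-BuMe2SiOTf in CH2Cl2 at −78 °C with Et3SiH as hydride donor to C2 should give racemic 5,7-bis(benzyloxy)-2-[4-(benzyloxy)phenyl]-3-{5,7-bis(benzyloxy)-2-[4-(benzyloxy)phenyl]-4-[(tert-butyldimethylsilyl)oxy]-2H-chromen-3-yl}-4H-chromen-4-one F3. The cationic charge after the first silylation should keep the second ring from reacting. Cleavage of the silyl enol ether with Bu4NF and AcOH in THF, followed by catalytic DBU, should come back to the route at 8.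

Step 5. The catalyst may tell the two enantiomers apart poorly, or may fail to reduce the crowded C4 ketone that lies between the 5-benzyloxy group and the C3 substituent. The fallback sets out from 8 and separates the enantiomers physically by preparative chromatography on a cellulose tris(3,5-dimethylphenylcarbamate) stationary phase. It comes back to the route at 9 and makes no new compound.

**Further compounds**
F1 | step 2 | 2-[4-(benzyloxy)phenyl]-3-{2-[4-(benzyloxy)phenyl]-2-oxoethyl}-5,7-difluoro-4H-chromen-4-one | O=C(Cc1c(-c2ccc(OCc3ccccc3)cc2)oc2cc(F)cc(F)c2c1=O)c1ccc(OCc2ccccc2)cc1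
F2 | step 2 | 2-[4-(benzyloxy)phenyl]-3-{1-[4-(benzyloxy)phenyl]-1,3-dioxo-3-(2,4,6-trifluorophenyl)propan-2-yl}-5,7-difluoro-4H-chromen-4-one | O=C(c1ccc(OCc2ccccc2)cc1)C(C(=O)c1c(F)cc(F)cc1F)c1c(-c2ccc(OCc3ccccc3)cc2)oc2cc(F)cc(F)c2c1=O
F3 | step 4 | racemic 5,7-bis(benzyloxy)-2-[4-(benzyloxy)phenyl]-3-{5,7-bis(benzyloxy)-2-[4-(benzyloxy)phenyl]-4-[(tert-butyldimethylsilyl)oxy]-2H-chromen-3-yl}-4H-chromen-4-one | CC(C)(C)[Si](C)(C)OC1=C(c2c(-c3ccc(OCc4ccccc4)cc3)oc3cc(OCc4ccccc4)cc(OCc4ccccc4)c3c2=O)C(c2ccc(OCc3ccccc3)cc2)Oc2cc(OCc3ccccc3)cc(OCc3ccccc3)c12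
F0 | step 5 | none | none
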